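The route rests on the α-hydroxy ketone of the seven-membered ring, C5(=O)–C4H(OH) in azulene numbering, which lies between the methyl-bearing alkene carbon C6 and the quaternary ring-fusion carbon C3a. Both flanking bonds, C5–C6 and C4–C3a, are made in one flask by a ring enlargement. The precursor is a cyclopentane that carries a neopentyl α-keto aldehyde on the quaternary carbon and a (Z)-iodoalkenyl side chain. Alkenyllithium cyclisation onto the ketone first builds a six-membered ring; an α-ketol rearrangement then shifts the quaternary carbon to the aldehyde carbon and gives the hydroazulene. The quaternary centre is set by catalysis, the other four by relay.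

Key step: step 9

Remark: in step 2 the enantiomer of the chiral imidazolinium salt is chosen that gives the (S) quaternary centre; compound 12 is carried as both epimers at the carbinol carbon that step 8 turns into the ketone.

Step 1
Reactants: 1 but-2-yn-1-ol
Product: 2 but-2-ynal
Conditions: activated MnO2, CH2Cl2, 23 °C; filtered solution used directly
Reagents that add atoms: none
Why: Activated MnO2 oxidises propargylic alcohols to ynals without over-oxidation (heterogeneous propargylic alcohol oxidation), and no stereocentre is formed.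

Step 2
Reactants: 3 3-methylcyclopent-2-en-1-one; 4 ethynyl(trimethyl)silane; 2 but-2-ynal
Product: 7 (2S,3S)-2-[(1R)-1-hydroxybut-2-yn-1-yl]-3-methyl-3-[1-(trimethylsilyl)ethenyl]cyclopentan-1-one, via alkenylalane 5 (not isolated), via aluminium enolate 6 (not isolated)
Conditions: 4, i-Bu2AlH, hexanes/THF, 55 °C; then 3, Cu(OTf)2 (5 mol %), chiral sulfonate-bearing imidazolinium salt (5 mol %), THF, −78 → −15 °C; then 2 (3 equiv), −78 °C; aq. potassium sodium tartrate
Reagents that add atoms: none
Why: Hydroalumination puts Al and Si on the same alkyne carbon, the chiral N-heterocyclic carbene–copper catalyst transfers this bulky alkenyl group to the β-carbon in an enantioselective conjugate addition that sets the (S) quaternary centre, and the regiodefined aluminium enolate then adds to the ynal through a closed Zimmerman–Traxler transition state on the face opposite the silylalkenyl group, which should give the trans, anti aldol (catalyst control for the quaternary carbon, substrate control for the two new centres).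

Step 3
Reactants: 7 (2S,3S)-2-[(1R)-1-hydroxybut-2-yn-1-yl]-3-methyl-3-[1-(trimethylsilyl)ethenyl]cyclopentan-1-one
Product: 8 (2S,3R)-3-ethenyl-2-[(1R)-1-hydroxybut-2-yn-1-yl]-3-methylcyclopentan-1-one
Conditions: CF3CO2H, CH2Cl2, 0 °C; aq. NaHCO3
Reagents that add atoms: none
Why: Ipso-protonation of the vinylsilane gives a β-silyl cation that loses the silyl group (protodesilylation), so the bulky group that steered the aldol becomes the plain vinyl group without touching a stereocentre.

Step 4
Reactants: 8 (2S,3R)-3-ethenyl-2-[(1R)-1-hydroxybut-2-yn-1-yl]-3-methylcyclopentan-1-one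
Product: 9 (1R,2S,3R)-3-ethenyl-2-[(1R)-1-hydroxybut-2-yn-1-yl]-3-methyl-1-(propan-2-yl)cyclopentan-1-ol
Conditions: i-PrMgCl (3 equiv), CeCl3, THF, −78 → 0 °C
Reagents that add atoms: isopropylmagnesium chloride, CC(C)[Mg]Cl
Why: The organocerium reagent adds to the enolisable ketone without enolisation or reduction and should enter from the face opposite the C2 side chain, cis to the C2 hydrogen, which sets the tertiary carbinol (substrate-controlled 1,2-addition of an organocerium reagent).

Step 5
Reactants: 9 (1R,2S,3R)-3-ethenyl-2-[(1R)-1-hydroxybut-2-yn-1-yl]-3-methyl-1-(propan-2-yl)cyclopentan-1-ol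
Product: 10 (1R,2S,3R)-3-ethenyl-2-[(1R,2Z)-1-hydroxy-3-iodobut-2-en-1-yl]-3-methyl-1-(propan-2-yl)cyclopentan-1-ol
Conditions: NaAlH2(OCH2CH2OCH3)2, THF, 0 → 23 °C; then I2, −78 °C; aq. Na2S2O3
Reagents that add atoms: iodine, II
Why: Alkoxide-directed trans-hydroalumination of the propargylic alcohol places aluminium on the distal alkyne carbon and iodinolysis with retention gives the (Z)-3-iodoalkene (hydroalumination–iodination), while the isolated vinyl group is inert.

Step 6
Reactants: 10 (1R,2S,3R)-3-ethenyl-2-[(1R,2Z)-1-hydroxy-3-iodobut-2-en-1-yl]-3-methyl-1-(propan-2-yl)cyclopentan-1-ol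
Product: 11 (1R,2S,3R)-2-[(1R,2Z)-1-{[tert-butyl(dimethyl)silyl]oxy}-3-iodobut-2-en-1-yl]-3-ethenyl-3-methyl-1-(propan-2-yl)cyclopentan-1-ol
Conditions: t-BuMe2SiOSO2CF3 (1.1 equiv), 2,6-lutidine, CH2Cl2, −78 °C
Reagents that add atoms: tert-butyldimethylsilyl trifluoromethanesulfonate, CC(C)(C)[Si](C)(C)OS(=O)(=O)C(F)(F)F
Why: The silyl triflate reacts with the secondary allylic hydroxyl much faster than with the hindered tertiary one (selective silyl ether formation), which protects it for the two oxidations.

Step 7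
Reactants: 11 (1R,2S,3R)-2-[(1R,2Z)-1-{[tert-butyl(dimethyl)silyl]oxy}-3-iodobut-2-en-1-yl]-3-ethenyl-3-methyl-1-(propan-2-yl)cyclopentan-1-ol
Product: 12 1-[(1S,2S,3R)-2-[(1R,2Z)-1-{[tert-butyl(dimethyl)silyl]oxy}-3-iodobut-2-en-1-yl]-3-hydroxy-1-methyl-3-(propan-2-yl)cyclopentyl]ethane-1,2-diol
Conditions: OsO4 (2 mol %), N-methylmorpholine N-oxide, acetone/H2O, 23 °C
Reagents that add atoms: N-methylmorpholine N-oxide, C[N+]1([O-])CCOCC1; water, O
Why: Catalytic OsO4 dihydroxylates the monosubstituted vinyl group in preference to the deactivated trisubstituted iodoalkene (catalytic osmium tetroxide/N-oxide dihydroxylation), and the new carbinol centre is removed in step 8, so its configuration does not matter.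

Step 8
Reactants: 12 1-[(1S,2S,3R)-2-[(1R,2Z)-1-{[tert-butyl(dimethyl)silyl]oxy}-3-iodobut-2-en-1-yl]-3-hydroxy-1-methyl-3-(propan-2-yl)cyclopentyl]ethane-1,2-diol
Product: 13 2-[(1S,2S,3R)-2-[(1R,2Z)-1-{[tert-butyl(dimethyl)silyl]oxy}-3-iodobut-2-en-1-yl]-3-hydroxy-1-methyl-3-(propan-2-yl)cyclopentyl]-2-oxoacetaldehyde
Conditions: (COCl)2, dimethyl sulfoxide, CH2Cl2, −78 °C; then Et3N, −78 → 0 °C; used crude
Reagents that add atoms: none
Why: Swern oxidation converts the secondary and the primary hydroxyl into carbonyls without C–C cleavage, cannot oxidise the tertiary alcohol and spares the silyl ether and the vinyl iodide, which gives the non-enolisable neopentyl α-keto aldehyde.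

Step 9
Reactants: 13 2-[(1S,2S,3R)-2-[(1R,2Z)-1-{[tert-butyl(dimethyl)silyl]oxy}-3-iodobut-2-en-1-yl]-3-hydroxy-1-methyl-3-(propan-2-yl)cyclopentyl]-2-oxoacetaldehyde
Product: 16 (1R,3aS,4R,8S,8aS)-8-{[tert-butyl(dimethyl)silyl]oxy}-1,4-dihydroxy-3a,6-dimethyl-1-(propan-2-yl)-2,3,3a,4,8,8a-hexahydroazulen-5(1H)-one, via lithium hemiaminal alkoxide 14 (not isolated), via α-hydroxy aldehyde 15 (not isolated)
Conditions: LiN(CH3)CH2CH2N(CH3)2 (2.2 equiv, from the amine and n-BuLi), THF, −78 °C; t-BuLi (3.2 equiv), −78 °C; then CH3OH, −78 → 40 °C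
Reagents that add atoms: none
Why: Proposed new method: the lithium amide adds only to the aldehyde and masks it as an α-amino alkoxide, iodine–lithium exchange then gives the (Z)-alkenyllithium, which closes a six-membered ring by 6-exo-trig addition to the adjacent ketone (bond from the methyl-bearing alkene carbon to the later ketone carbon) and leaves a trans-fused hexahydroindene with a tertiary alkoxide next to the masked aldehyde. Methanol releases the aldehyde, and the lithium α-hydroxy aldehyde undergoes an α-ketol (acyloin) rearrangement in which the quaternary ring-fusion carbon migrates from the carbinol carbon to the aldehyde carbon (bond from the later CH(OH) carbon to the quaternary carbon), so the six-membered ring is enlarged to the seven-membered ring by a 1,2-shift. The closest known reaction types are the in situ protection of aldehydes as lithium α-amino alkoxides, the anionic cyclisation of alkenyllithiums onto ketones and the base-mediated ring-expanding α-ketol rearrangement of 1-hydroxycycloalkanecarbaldehydes; their union in one flask on an α-keto aldehyde has not been shown. The quaternary carbon migrates with retention, so its configuration and the trans ring fusion come from step 2, while the new carbinol centre is set under thermodynamic control because the α-ketol equilibrates through the reversible shift and the enediolate, which should place the hydroxyl equatorial and cis to the angular methyl. The step needs ketone-over-aldehyde chemoselectivity, secured by the amide mask and by six- against seven-membered ring closure, and migration of the quaternary carbon and not of the alkenyl carbon, secured because only that shift leads to the conjugated enone, the thermodynamic sink.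

Step 10
Reactants: 16 (1R,3aS,4R,8S,8aS)-8-{[tert-butyl(dimethyl)silyl]oxy}-1,4-dihydroxy-3a,6-dimethyl-1-(propan-2-yl)-2,3,3a,4,8,8a-hexahydroazulen-5(1H)-one
Product: 17 (1R,3aS,4R,8S,8aS)-1,4,8-trihydroxy-3a,6-dimethyl-1-(propan-2-yl)-2,3,3a,4,8,8a-hexahydroazulen-5(1H)-one
Conditions: HF·pyridine, pyridine, THF, 0 → 23 °C
Reagents that add atoms: none
Why: Buffered fluoride cleaves the silyl ether (desilylation) under non-basic conditions that spare the α-hydroxy enone and the tertiary alcohol.

Step 11
Reactants: 17 (1R,3aS,4R,8S,8aS)-1,4,8-trihydroxy-3a,6-dimethyl-1-(propan-2-yl)-2,3,3a,4,8,8a-hexahydroazulen-5(1H)-one; 18 4-methoxybenzoyl chloride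
Product: 19 (1R,3aS,4R,8S,8aS)-1,4-dihydroxy-3a,6-dimethyl-5-oxo-1-(propan-2-yl)-1,2,3,3a,4,5,8,8a-octahydroazulen-8-yl 4-methoxybenzoate
Conditions: 18 (1.1 equiv), pyridine, 4-(dimethylamino)pyridine (cat.), CH2Cl2, 0 °C
Reagents that add atoms: none
Why: Nucleophilic-catalysed acylation should take place at the allylic C8 hydroxyl, because the C4 hydroxyl sits between the ketone and the quaternary carbon and the C1 hydroxyl is tertiary (site-selective esterification), and no stereocentre is affected.

Compound list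
1 | but-2-yn-1-ol | CC#CCO | starting material
2 | but-2-ynal | CC#CC=O | intermediate
3 | 3-methylcyclopent-2-en-1-one | CC1=CC(=O)CC1 | starting material
4 | ethynyl(trimethyl)silane | C#C[Si](C)(C)C | starting material
5 | bis(2-methylpropyl)[1-(trimethylsilyl)ethenyl]alumane | CC(C)C[Al](CC(C)C)C(=C)[Si](C)(C)C | intermediate
6 | bis(2-methylpropyl)aluminium (3S)-3-methyl-3-[1-(trimethylsilyl)ethenyl]cyclopent-1-en-1-olate | C[C@]1(C(=C)[Si](C)(C)C)CCC(O[Al](CC(C)C)CC(C)C)=C1 | intermediate
7 | (2S,3S)-2-[(1R)-1-hydroxybut-2-yn-1-yl]-3-methyl-3-[1-(trimethylsilyl)ethenyl]cyclopentan-1-one | CC#C[C@H](O)[C@H]1C(=O)CC[C@]1(C)C(=C)[Si](C)(C)C | intermediate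
8 | (2S,3R)-3-ethenyl-2-[(1R)-1-hydroxybut-2-yn-1-yl]-3-methylcyclopentan-1-one | CC#C[C@H](O)[C@H]1C(=O)CC[C@]1(C)C=C | intermediate
9 | (1R,2S,3R)-3-ethenyl-2-[(1R)-1-hydroxybut-2-yn-1-yl]-3-methyl-1-(propan-2-yl)cyclopentan-1-ol | CC#C[C@H](O)[C@H]1[C@](O)(C(C)C)CC[C@]1(C)C=C | intermediate
10 | (1R,2S,3R)-3-ethenyl-2-[(1R,2Z)-1-hydroxy-3-iodobut-2-en-1-yl]-3-methyl-1-(propan-2-yl)cyclopentan-1-ol | I/C(C)=C\[C@H](O)[C@H]1[C@](O)(C(C)C)CC[C@]1(C)C=C | intermediate
11 | (1R,2S,3R)-2-[(1R,2Z)-1-{[tert-butyl(dimethyl)silyl]oxy}-3-iodobut-2-en-1-yl]-3-ethenyl-3-methyl-1-(propan-2-yl)cyclopentan-1-ol | I/C(C)=C\[C@H](O[Si](C)(C)C(C)(C)C)[C@H]1[C@](O)(C(C)C)CC[C@]1(C)C=C | intermediate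
12 | 1-[(1S,2S,3R)-2-[(1R,2Z)-1-{[tert-butyl(dimethyl)silyl]oxy}-3-iodobut-2-en-1-yl]-3-hydroxy-1-methyl-3-(propan-2-yl)cyclopentyl]ethane-1,2-diol, both epimers at C1 of the diol | I/C(C)=C\[C@H](O[Si](C)(C)C(C)(C)C)[C@H]1[C@](O)(C(C)C)CC[C@]1(C)C(O)CO | intermediate
13 | 2-[(1S,2S,3R)-2-[(1R,2Z)-1-{[tert-butyl(dimethyl)silyl]oxy}-3-iodobut-2-en-1-yl]-3-hydroxy-1-methyl-3-(propan-2-yl)cyclopentyl]-2-oxoacetaldehyde | I/C(C)=C\[C@H](O[Si](C)(C)C(C)(C)C)[C@H]1[C@](O)(C(C)C)CC[C@]1(C)C(=O)C=O | intermediate
14 | dilithium salt of 13 with the tertiary hydroxyl deprotonated and the aldehyde carbon bearing O–Li and the [2-(dimethylamino)ethyl](methyl)amino group | I/C(C)=C\[C@H](O[Si](C)(C)C(C)(C)C)[C@H]1[C@]([O-])(C(C)C)CC[C@]1(C)C(=O)C([O-])N(C)CCN(C)C.[Li+].[Li+] | intermediate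
15 | (1R,3aS,7S,7aS)-7-{[tert-butyl(dimethyl)silyl]oxy}-1,4-dihydroxy-3a,5-dimethyl-1-(propan-2-yl)-2,3,3a,4,7,7a-hexahydro-1H-indene-4-carbaldehyde, C4 configuration not defined, present as its lithium alkoxide | CC1=C[C@H](O[Si](C)(C)C(C)(C)C)[C@H]2[C@](O)(C(C)C)CC[C@]2(C)C1(O)C=O | intermediate
16 | (1R,3aS,4R,8S,8aS)-8-{[tert-butyl(dimethyl)silyl]oxy}-1,4-dihydroxy-3a,6-dimethyl-1-(propan-2-yl)-2,3,3a,4,8,8a-hexahydroazulen-5(1H)-one | CC1=C[C@H](O[Si](C)(C)C(C)(C)C)[C@H]2[C@](O)(C(C)C)CC[C@]2(C)[C@@H](O)C1=O | intermediate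
17 | (1R,3aS,4R,8S,8aS)-1,4,8-trihydroxy-3a,6-dimethyl-1-(propan-2-yl)-2,3,3a,4,8,8a-hexahydroazulen-5(1H)-one | CC1=C[C@H](O)[C@H]2[C@](O)(C(C)C)CC[C@]2(C)[C@@H](O)C1=O | intermediate
18 | 4-methoxybenzoyl chloride | COc1ccc(C(Cl)=O)cc1 | starting material
19 | (1R,3aS,4R,8S,8aS)-1,4-dihydroxy-3a,6-dimethyl-5-oxo-1-(propan-2-yl)-1,2,3,3a,4,5,8,8a-octahydroazulen-8-yl 4-methoxybenzoate | COc1ccc(C(=O)O[C@H]2C=C(C)C(=O)[C@H](O)[C@@]3(C)CC[C@@](O)(C(C)C)[C@H]23)cc1 | target

Total step count: 11. Longest linear sequence: 11 steps (1 → 2 → 7 → 8 → 9 → 10 → 11 → 12 → 13 → 16 → 17 → 19).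

Steps most likely to fail

Step 9 (Proposed new method). The amide mask may not hold: the alkenyllithium may add to the aldehyde carbon, or the hemiaminal alkoxide may pass a hydride to the neighbouring ketone. The hindered ketone may resist ring closure, and the alkenyl carbon may migrate before the system has equilibrated. The fallback uses known separate steps; it sets out from 13 and comes back at 16. The aldehyde of 13 is converted selectively into its dimethyl acetal, the α-keto acetal F1 (HC(OCH3)3, CH3OH, pyridinium p-toluenesulfonate). Iodine–lithium exchange with t-BuLi at −78 °C then closes the six-membered ring onto the ketone and gives the isolated tertiary alcohol, the hydroxy acetal F2. Mild hydrolysis (LiBF4, wet CH3CN) frees the α-hydroxy aldehyde 15, and Al(Ot-Bu)3 in toluene or K2CO3 in CH3OH effects the ring-expanding α-ketol rearrangement to 16 as an operation of its own.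

Step 2. The aldol of the aluminium enolate with a slim ynal may show poor control at the carbinol carbon (open against closed transition state), and excess alkenylalane may consume the aldehyde. The fallback sets out from 9, carried on as a mixture of carbinol epimers, and comes back at 9. Dess–Martin periodinane oxidises the secondary alcohol to the ynone F3, and a Corey–Bakshi–Shibata reduction ((R)-2-methyl-oxazaborolidine, BH3·S(CH3)2) resets the carbinol by reagent control, the alkynyl group acting as the small substituent.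

Step 3. Protonolysis of the C–Si bond may be accompanied by acid-induced dehydration of the β-hydroxy ketone or by ionisation and rearrangement of the propargylic alcohol. The fallback sets out from 7 and comes back at 8. Iododesilylation with N-iodosuccinimide in CH3CN at 0 °C gives the 1-iodoethenyl ketone F4, and palladium-catalysed formate reduction (Pd(OAc)2, PPh3, HCO2H, Et3N) replaces iodine by hydrogen.

Further compounds
F1 | step 9 | dimethyl acetal of the aldehyde of 13: 1-[(1S,2S,3R)-2-[(1R,2Z)-1-{[tert-butyl(dimethyl)silyl]oxy}-3-iodobut-2-en-1-yl]-3-hydroxy-1-methyl-3-(propan-2-yl)cyclopentyl]-2,2-dimethoxyethan-1-one | I/C(C)=C\[C@H](O[Si](C)(C)C(C)(C)C)[C@H]1[C@](O)(C(C)C)CC[C@]1(C)C(=O)C(OC)OC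
F2 | step 9 | (1R,3aS,7S,7aS)-7-{[tert-butyl(dimethyl)silyl]oxy}-4-(dimethoxymethyl)-3a,5-dimethyl-1-(propan-2-yl)-2,3,3a,4,7,7a-hexahydro-1H-indene-1,4-diol, C4 configuration not defined | CC1=C[C@H](O[Si](C)(C)C(C)(C)C)[C@H]2[C@](O)(C(C)C)CC[C@]2(C)C1(O)C(OC)OC
F3 | step 2 | ynone from 9 by oxidation of its secondary carbinol: 1-[2-ethenyl-5-hydroxy-2-methyl-5-(propan-2-yl)cyclopentyl]but-2-yn-1-one with the ring configuration of 9 | CC#CC(=O)[C@H]1[C@](O)(C(C)C)CC[C@]1(C)C=C
F4 | step 3 | (2S,3S)-2-[(1R)-1-hydroxybut-2-yn-1-yl]-3-(1-iodoethenyl)-3-methylcyclopentan-1-one | CC#C[C@H](O)[C@H]1C(=O)CC[C@]1(C)C(I)=C
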